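The route rests on disconnecting the aryl ether bond O1–C8a of the chromanone (ring C) instead of the usual O1–C2 bond. The C2 stereocentre is set first, in an open-chain (S)-β-hydroxy ketone made by a catalytic asymmetric Mukaiyama aldol addition. The ring is then closed by an intramolecular nucleophilic aromatic substitution: the C2 alkoxide displaces fluoride from C8a of ring A, which is activated by the C4 carbonyl on the neighbouring C4a. In one operation this forms ring C and carries the stereocentre through untouched, because its C–O bond is never broken. The precursor is an ortho-fluoroaryl aldol whose fluorine also directs the regioselective prenylation at C8.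

Key step: step 6

Remark: 2,2-dimethyl-2H-chromene-6-carbaldehyde (13) is taken as a catalogue compound.
Remark: the (S,S)-bisphosphoramide is assumed to direct the enol ether to the Si face of the aldehyde, which is the face that gives the S carbinol; if the sense proves opposite, the antipodal catalyst is used in the same way.

Step 1
Reactants: 1 4-bromo-3-fluorophenol
Product: 2 1-bromo-2-fluoro-4-(methoxymethoxy)benzene
Conditions: MOMCl, i-Pr2NEt, CH2Cl2, 0 °C to rt
Reagents that add atoms: chloromethyl methyl ether (MOMCl), COCCl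
Why: O-alkylation of the phenol with the chloromethyl ether under amine base (MOM protection) should mask the phenol and install the group that later helps direct the ortho-lithiation.

Step 2
Reactants: 2 1-bromo-2-fluoro-4-(methoxymethoxy)benzene; 3 prenyl bromide (1-bromo-3-methylbut-2-ene)
Product: 6 1-bromo-2-fluoro-4-(methoxymethoxy)-3-(3-methylbut-2-en-1-yl)benzene, via aryllithium 4 (not isolated), via arylcopper 5 (not isolated)
Conditions: LiN(i-Pr)2, THF, −78 °C; CuBr·SMe2, −78 to −40 °C; then 3, −40 to 0 °C
Reagents that add atoms: none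
Why: Directed ortho-metalation should occur at the C–H between fluorine and the MOM ether, the most acidic site, without bromine–lithium exchange because an amide base is used, and the arylcopper formed by transmetalation should be alkylated by the allylic bromide at its unhindered primary terminus (copper-mediated allylic substitution).

Step 3
Reactants: 6 1-bromo-2-fluoro-4-(methoxymethoxy)-3-(3-methylbut-2-en-1-yl)benzene; 7 N-methoxy-N-methylacetamide
Product: 10 1-[2-fluoro-4-(methoxymethoxy)-3-(3-methylbut-2-en-1-yl)phenyl]ethan-1-one, via aryllithium 8 (not isolated), via lithium hemiaminal alkoxide 9 (not isolated)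
Conditions: n-BuLi, THF, −78 °C; then 7, −78 to −40 °C; aq NH4Cl
Reagents that add atoms: none
Why: Bromine–lithium exchange at −78 °C should be faster than any deprotonation and precede loss of LiF from the ortho-fluoroaryllithium, and the chelated tetrahedral adduct should release the methyl ketone only on work-up (Weinreb ketone synthesis).

Step 4
Reactants: 10 1-[2-fluoro-4-(methoxymethoxy)-3-(3-methylbut-2-en-1-yl)phenyl]ethan-1-one
Product: 12 {1-[2-fluoro-4-(methoxymethoxy)-3-(3-methylbut-2-en-1-yl)phenyl]ethenyl}oxy(trimethyl)silane, via lithium enolate 11 (not isolated)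
Conditions: LiN(SiMe3)2, THF, −78 °C; Me3SiCl, −78 to 0 °C; pentane, filtration
Reagents that add atoms: chlorotrimethylsilane, C[Si](C)(C)Cl
Why: Kinetic enolisation of the methyl ketone and O-silylation of the lithium enolate (silyl enol ether formation) should give the enol ether, which a non-aqueous work-up keeps intact.

Step 5
Reactants: 12 {1-[2-fluoro-4-(methoxymethoxy)-3-(3-methylbut-2-en-1-yl)phenyl]ethenyl}oxy(trimethyl)silane; 13 2,2-dimethyl-2H-chromene-6-carbaldehyde
Product: 15 (3S)-3-(2,2-dimethyl-2H-chromen-6-yl)-1-[2-fluoro-4-(methoxymethoxy)-3-(3-methylbut-2-en-1-yl)phenyl]-3-hydroxypropan-1-one, via trichlorosilyl aldolate 14 (not isolated)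
Conditions: SiCl4, (S,S)-bisphosphoramide (pentane-1,5-diyl-linked bis-phosphoramide of N,N′-dimethyl-1,1′-binaphthyl-2,2′-diamine, 5 mol%), i-Pr2NEt (10 mol%), CH2Cl2, −78 °C; aq NaHCO3
Reagents that add atoms: none
Why: In this Lewis-base-activated Mukaiyama aldol addition the chiral phosphoramide-bound trichlorosilyl cation should bind the aromatic aldehyde and expose its Si face to the enol ether, so the carbinol centre (the later C2) is set as S under catalyst control.

Step 6
Reactants: 15 (3S)-3-(2,2-dimethyl-2H-chromen-6-yl)-1-[2-fluoro-4-(methoxymethoxy)-3-(3-methylbut-2-en-1-yl)phenyl]-3-hydroxypropan-1-one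
Product: 17 (2S)-2-(2,2-dimethyl-2H-chromen-6-yl)-7-(methoxymethoxy)-8-(3-methylbut-2-en-1-yl)-2,3-dihydro-4H-chromen-4-one, via potassium alkoxide 16 (not isolated)
Conditions: KN(SiMe3)2 (1.0 equiv), THF, −78 to 0 °C; pH 7 buffer
Reagents that add atoms: none
Why: KN(SiMe3)2 should deprotonate the hydroxyl irreversibly, the alkoxide adds to the fluorine-bearing ring carbon (the future C8a) to give a Meisenheimer adduct whose charge is held as the enolate of the ortho ketone (the future C4), and fluoride is then expelled (addition–elimination, intramolecular SNAr). The closest known reaction type is the base-mediated cyclisation of ortho-fluoroaryl ketones that carry a tethered alkoxide or enolate oxygen, which gives chromanones and chromones. The one ring closed is the six-membered pyranone ring C, by 6-endo-trig attack of oxygen on the C4a=C8a bond of the aryl ketone, seen as a vinylogous acyl fluoride. No stereocentre is formed: the S centre from step 5 becomes C2 with retention, because only its O–H bond and not its C–O bond takes part. The step needs ring closure to outrun retro-aldol cleavage and E1cB dehydration of the aldolate; the low temperature, exactly one equivalent of a non-nucleophilic base, fluoride as the fastest SNAr leaving group and the short tether should secure this, while the MOM ether (instead of a deactivating phenoxide) keeps ring A electrophilic and the single fluorine leaves no regiochemical choice.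

Step 7
Reactants: 17 (2S)-2-(2,2-dimethyl-2H-chromen-6-yl)-7-(methoxymethoxy)-8-(3-methylbut-2-en-1-yl)-2,3-dihydro-4H-chromen-4-one
Product: 18 (2S)-2-(2,2-dimethyl-2H-chromen-6-yl)-7-hydroxy-8-(3-methylbut-2-en-1-yl)-2,3-dihydro-4H-chromen-4-one
Conditions: HCl (1 M in MeOH), rt
Reagents that add atoms: none
Why: Acid-catalysed acetal exchange with methanol (MOM deprotection) should free the C7 phenol, and dilute acid at room temperature is chosen so that neither the ortho-prenyl group cyclises onto the phenol nor the C2 centre, which epimerises only through base-induced ring opening, is disturbed.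

Compound list
1 | 4-bromo-3-fluorophenol | Oc1ccc(Br)c(F)c1 | starting material
2 | 1-bromo-2-fluoro-4-(methoxymethoxy)benzene | COCOc1ccc(Br)c(F)c1 | intermediate
3 | prenyl bromide (1-bromo-3-methylbut-2-ene) | CC(C)=CCBr | starting material
4 | [3-bromo-2-fluoro-6-(methoxymethoxy)phenyl]lithium (not isolated) | [Li]c1c(F)c(Br)ccc1OCOC | intermediate
5 | [3-bromo-2-fluoro-6-(methoxymethoxy)phenyl]copper (not isolated) | [Cu]c1c(F)c(Br)ccc1OCOC | intermediate
6 | 1-bromo-2-fluoro-4-(methoxymethoxy)-3-(3-methylbut-2-en-1-yl)benzene | COCOc1ccc(Br)c(F)c1CC=C(C)C | intermediate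
7 | N-methoxy-N-methylacetamide | CC(=O)N(C)OC | starting material
8 | [2-fluoro-4-(methoxymethoxy)-3-(3-methylbut-2-en-1-yl)phenyl]lithium (not isolated) | [Li]c1ccc(OCOC)c(CC=C(C)C)c1F | intermediate
9 | lithium 1-[2-fluoro-4-(methoxymethoxy)-3-(3-methylbut-2-en-1-yl)phenyl]-1-[methoxy(methyl)amino]ethan-1-olate (not isolated) | CC(O[Li])(N(C)OC)c1ccc(OCOC)c(CC=C(C)C)c1F | intermediate
10 | 1-[2-fluoro-4-(methoxymethoxy)-3-(3-methylbut-2-en-1-yl)phenyl]ethan-1-one | CC(=O)c1ccc(OCOC)c(CC=C(C)C)c1F | intermediate
11 | lithium 1-[2-fluoro-4-(methoxymethoxy)-3-(3-methylbut-2-en-1-yl)phenyl]ethen-1-olate (not isolated) | C=C(O[Li])c1ccc(OCOC)c(CC=C(C)C)c1F | intermediate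
12 | {1-[2-fluoro-4-(methoxymethoxy)-3-(3-methylbut-2-en-1-yl)phenyl]ethenyl}oxy(trimethyl)silane | C=C(O[Si](C)(C)C)c1ccc(OCOC)c(CC=C(C)C)c1F | intermediate
13 | 2,2-dimethyl-2H-chromene-6-carbaldehyde | CC1(C)C=Cc2cc(C=O)ccc2O1 | starting material
14 | (3S)-3-(2,2-dimethyl-2H-chromen-6-yl)-1-[2-fluoro-4-(methoxymethoxy)-3-(3-methylbut-2-en-1-yl)phenyl]-3-[(trichlorosilyl)oxy]propan-1-one (not isolated) | CC(C)=CCc1c(OCOC)ccc(C(=O)C[C@H](O[Si](Cl)(Cl)Cl)c2ccc3OC(C)(C)C=Cc3c2)c1F | intermediate
15 | (3S)-3-(2,2-dimethyl-2H-chromen-6-yl)-1-[2-fluoro-4-(methoxymethoxy)-3-(3-methylbut-2-en-1-yl)phenyl]-3-hydroxypropan-1-one | CC(C)=CCc1c(OCOC)ccc(C(=O)C[C@H](O)c2ccc3OC(C)(C)C=Cc3c2)c1F | intermediate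
16 | potassium (1S)-1-(2,2-dimethyl-2H-chromen-6-yl)-3-[2-fluoro-4-(methoxymethoxy)-3-(3-methylbut-2-en-1-yl)phenyl]-3-oxopropan-1-olate (not isolated) | CC(C)=CCc1c(OCOC)ccc(C(=O)C[C@H](O[K])c2ccc3OC(C)(C)C=Cc3c2)c1F | intermediate
17 | (2S)-2-(2,2-dimethyl-2H-chromen-6-yl)-7-(methoxymethoxy)-8-(3-methylbut-2-en-1-yl)-2,3-dihydro-4H-chromen-4-one | CC(C)=CCc1c(OCOC)ccc2c1O[C@H](c1ccc3c(c1)C=CC(C)(C)O3)CC2=O | intermediate
18 | (2S)-2-(2,2-dimethyl-2H-chromen-6-yl)-7-hydroxy-8-(3-methylbut-2-en-1-yl)-2,3-dihydro-4H-chromen-4-one | CC(C)=CCc1c(O)ccc2c1O[C@H](c1ccc3c(c1)C=CC(C)(C)O3)CC2=O | target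

Total step count: 7. Longest linear sequence: 7 steps (1 to 18).

Steps most likely to fail

Step 6. Retro-aldol cleavage or E1cB dehydration of the potassium aldolate may compete with ring closure, and the product may ring-open under base, so that material is lost and the configuration at C2 erodes. The fallback sets out from 15 and removes the carbonyl group during the ring closure. Reduction with NaBH4 (MeOH, 0 °C) should give (3S)-3-(2,2-dimethyl-2H-chromen-6-yl)-1-[2-fluoro-4-(methoxymethoxy)-3-(3-methylbut-2-en-1-yl)phenyl]propane-1,3-diol F1 as a mixture of C1 epimers, which can neither fragment nor dehydrate by these paths. Double deprotonation (KN(SiMe3)2, THF/DMPU, 60 °C) and intramolecular SNAr of the C3 alkoxide on the now unactivated fluoroarene (the C1 alkoxide cannot reach the fluorinated carbon) should give (2S)-2-(2,2-dimethyl-2H-chromen-6-yl)-7-(methoxymethoxy)-8-(3-methylbut-2-en-1-yl)-3,4-dihydro-2H-chromen-4-ol F2, again forming the O1–C8a bond. Oxidation of the benzylic alcohol with Dess–Martin periodinane (NaHCO3, CH2Cl2, rt) comes back to the route at 17.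

Step 5. Facial selectivity may be insufficient, or the electron-rich benzylic silyl ether may ionise under the Lewis acid, which would lower the optical purity or lead to elimination. The fallback sets out from 10 and 13 and builds the carbinol by a formal asymmetric hydration of an enone. Claisen–Schmidt condensation (KOH, EtOH, rt) should give (2E)-3-(2,2-dimethyl-2H-chromen-6-yl)-1-[2-fluoro-4-(methoxymethoxy)-3-(3-methylbut-2-en-1-yl)phenyl]prop-2-en-1-one F3. Copper-catalysed enantioselective conjugate borylation (B2pin2, CuCl, NaOt-Bu, a Josiphos-type ferrocenyl diphosphine of the antipode that gives the S boronate, MeOH, THF, rt) should give (3S)-3-(2,2-dimethyl-2H-chromen-6-yl)-1-[2-fluoro-4-(methoxymethoxy)-3-(3-methylbut-2-en-1-yl)phenyl]-3-(4,4,5,5-tetramethyl-1,3,2-dioxaborolan-2-yl)propan-1-one F4. Oxidation of the C–B bond with retention (NaBO3·4H2O, THF/H2O, rt) comes back to the route at 15.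

Step 2. The arylcopper may attack the tertiary terminus of the allylic bromide and give the 1,1-dimethylallyl isomer, or the allylic substitution may be sluggish at the hindered position between fluorine and the MOM ether. The fallback sets out from 2 and installs the prenyl group in two stages. The same lithiation and transmetalation (LiN(i-Pr)2, THF, −78 °C; CuBr·SMe2), followed by allyl bromide, for which both termini are equivalent, should give 1-bromo-2-fluoro-4-(methoxymethoxy)-3-(prop-2-en-1-yl)benzene F5. Olefin cross-metathesis with 2-methylbut-2-ene (second-generation Grubbs catalyst, CH2Cl2, 40 °C) should convert the allyl into the prenyl group and comes back to the route at 6.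

Further compounds
F1 | step 6 | (3S)-3-(2,2-dimethyl-2H-chromen-6-yl)-1-[2-fluoro-4-(methoxymethoxy)-3-(3-methylbut-2-en-1-yl)phenyl]propane-1,3-diol | CC(C)=CCc1c(OCOC)ccc(C(O)C[C@H](O)c2ccc3OC(C)(C)C=Cc3c2)c1F
F2 | step 6 | (2S)-2-(2,2-dimethyl-2H-chromen-6-yl)-7-(methoxymethoxy)-8-(3-methylbut-2-en-1-yl)-3,4-dihydro-2H-chromen-4-ol | CC(C)=CCc1c(OCOC)ccc2c1O[C@H](c1ccc3c(c1)C=CC(C)(C)O3)CC2O
F3 | step 5 | (2E)-3-(2,2-dimethyl-2H-chromen-6-yl)-1-[2-fluoro-4-(methoxymethoxy)-3-(3-methylbut-2-en-1-yl)phenyl]prop-2-en-1-one | CC(C)=CCc1c(OCOC)ccc(C(=O)/C=C/c2ccc3OC(C)(C)C=Cc3c2)c1F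
F4 | step 5 | (3S)-3-(2,2-dimethyl-2H-chromen-6-yl)-1-[2-fluoro-4-(methoxymethoxy)-3-(3-methylbut-2-en-1-yl)phenyl]-3-(4,4,5,5-tetramethyl-1,3,2-dioxaborolan-2-yl)propan-1-one | CC(C)=CCc1c(OCOC)ccc(C(=O)C[C@H](B2OC(C)(C)C(C)(C)O2)c2ccc3OC(C)(C)C=Cc3c2)c1F
F5 | step 2 | 1-bromo-2-fluoro-4-(methoxymethoxy)-3-(prop-2-en-1-yl)benzene | COCOc1ccc(Br)c(F)c1CC=C
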